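**Assumption:** the enantiomer of the iron phosphate catalyst is chosen to give the (2S,3S) series; the sense of induction must be confirmed on the first run (ECD or X-ray).

## Retrosynthetic overview

1. Starting materials are two commercial stilbenes, oxyresveratrol (1) and resveratrol (2), both used without protecting groups.
2. Ring formed first, the benzofuran (O1–C2 bond): oxidative cyclisation of the 2-hydroxystilbene 1 through quinone methide 3 to moracin M (4).
3. Ring formed second, the trans-dihydrobenzofuran (C3–C3a and C2–O1 in one operation): oxidative [3+2] hetero-coupling of 2 (at C8) with the carbon between the two hydroxyls of 4, through para-quinone methide 5, to target 6.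
4. Stereochemistry: C3 is set in the C–C coupling by a chiral iron(III) phosphate; C2 is set trans by the oxa-Michael closure of 5.

## Route

Step 1
Reactants: 1 oxyresveratrol
Product: 4 moracin M, via benzofuranone quinone methide 3 (not isolated)
Conditions: PhI(OAc)2 (1.05 equiv, added over 2 h), MeCN, 0 °C → rt, 0.02 M
Reagents that add atoms: none
Why: Hypervalent-iodine oxidative cyclisation of a 2-hydroxystilbene to a 2-arylbenzofuran (biomimetic phenol oxidation with quinone-methide trapping): two-electron oxidation of the 2,4-dihydroxystyryl phenol puts the positive charge on the stilbene carbon bearing the 3,5-dihydroxyphenyl ring, the ortho hydroxyl closes the five-membered ring to 3, and tautomerisation aromatises it to 4; the 3,5-dihydroxyphenyl ring is not oxidised by one equivalent at 0 °C, high dilution suppresses intermolecular coupling, and no stereocentre survives.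

Step 2
Reactants: 2 resveratrol; 4 moracin M
Product: 6 target (2S,3S)-trans-dihydrobenzofuran, via para-quinone methide 5 (not isolated)
Conditions: Fe[3,3′-bis(3,5-(CF3)2C6H3)-BINOL phosphate]3 (10 mol%, the enantiomer that gives 2S,3S), t-BuOOt-Bu (1.1 equiv), 4 (3 equiv, excess recovered), 2 added over 8 h, HFIP/ClCH2CH2Cl 1:1, 0 °C
Reagents that add atoms: none
Why: Proposed new method: an iron(III)/peroxide oxidative [3+2] phenol–alkene coupling run on a chiral BINOL-phosphate iron centre, in which 2 (the most easily oxidised phenol present, kept at low concentration to starve its homo-dimerisation) is oxidised at iron to its C8-centred radical, this is attacked by C4′ of 4 held on iron through one resorcinol oxygen and hydrogen-bonded to a phosphate oxygen through the other (two-point binding that only the resorcinol ring of 4 can offer, presenting the carbon between the two hydroxyls and one face of C8, which sets C3), a second one-electron oxidation and rearomatisation give para-quinone methide 5, and 5-exo-trig oxa-Michael addition of the flanking phenol anti to the C3 aryl sets C2 trans (any cis material equilibrates to trans by reversible ring opening at C2 without touching C3); the peroxide does not react with phenols off the metal, so there is no achiral background oxidation, and the closest known reaction types are the racemic iron(III)-catalysed oxidative [3+2] coupling of phenols with styrenes to dihydrobenzofurans, iron/t-BuOOt-Bu phenol cross-coupling in HFIP, the chiral iron(III) BINOL-phosphate enantioselective oxidative coupling of 2-naphthols, and the uncatalysed biomimetic oxidative dimerisation of resveratrol to viniferins.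

## Compound list

1 | oxyresveratrol, (E)-4-[2-(3,5-dihydroxyphenyl)ethenyl]benzene-1,3-diol | Oc1ccc(/C=C/c2cc(O)cc(O)c2)c(O)c1 | starting material
2 | resveratrol, (E)-5-[2-(4-hydroxyphenyl)ethenyl]benzene-1,3-diol | Oc1ccc(/C=C/c2cc(O)cc(O)c2)cc1 | starting material
3 | 2-(3,5-dihydroxyphenyl)-2H-1-benzofuran-6-one (quinone-methide tautomer of 4; racemic at C2, centre lost on aromatisation) | O=C1C=C2OC(c3cc(O)cc(O)c3)C=C2C=C1 | intermediate
4 | moracin M, 5-(6-hydroxy-1-benzofuran-2-yl)benzene-1,3-diol | Oc1ccc2cc(-c3cc(O)cc(O)c3)oc2c1 | intermediate
5 | 4-[(2S)-2-[2,6-dihydroxy-4-(6-hydroxy-1-benzofuran-2-yl)phenyl]-2-(3,5-dihydroxyphenyl)ethylidene]cyclohexa-2,5-dien-1-one | O=C1C=CC(=C[C@@H](c2cc(O)cc(O)c2)c2c(O)cc(-c3cc4ccc(O)cc4o3)cc2O)C=C1 | intermediate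
6 | 5-[(2S,3S)-4-hydroxy-6-(6-hydroxy-1-benzofuran-2-yl)-2-(4-hydroxyphenyl)-2,3-dihydro-1-benzofuran-3-yl]benzene-1,3-diol (2,3-trans) | Oc1ccc([C@H]2Oc3cc(-c4cc5ccc(O)cc5o4)cc(O)c3[C@@H]2c2cc(O)cc(O)c2)cc1 | target

## Step count and risks

Total step count: 2. Longest linear sequence: 2 steps (1 → 4 → 6); 2 enters at step 2.

The route has only two steps, so the three entries are step 2 twice (two independent failure modes) and step 1.

**1. Step 2, hetero-coupling and site of attack on 4.** Uncatalysed oxidations of 2 give mainly its own δ-viniferin-type dimer. Compound 4 also offers three competing carbon sites: between the hydroxyls (wanted), ortho to the benzofuranyl, and C5/C7 of the hydroxybenzofuran ring. Fallback, setting out from 2 and returning at 6: replace 4 by purchased 3,5-dihydroxybenzaldehyde (O=Cc1cc(O)cc(O)c1). It has a single phenolic ring and is not oxidised under the conditions, so it can be used at 10 equiv with 2 added slowly. Like 3,5-dihydroxybenzoates, it is substituted between its two hydroxyls, because the positions ortho to the carbonyl are deactivated and hindered. The same chiral iron/peroxide coupling then gives (2S,3S)-3-(3,5-dihydroxyphenyl)-4-hydroxy-2-(4-hydroxyphenyl)-2,3-dihydro-1-benzofuran-6-carbaldehyde F1. Ohira–Bestmann homologation (dimethyl (1-diazo-2-oxopropyl)phosphonate, K2CO3, MeOH, rt) converts it into 5-[(2S,3S)-6-ethynyl-4-hydroxy-2-(4-hydroxyphenyl)-2,3-dihydro-1-benzofuran-3-yl]benzene-1,3-diol F2. Domino Sonogashira coupling/5-endo-dig cyclisation with 4-iodoresorcinol (Oc1ccc(I)c(O)c1; PdCl2(PPh3)2, CuI, Et3N, DMF, 60 °C) builds the 6-hydroxybenzofuran and gives 6. In this variant the benzofuran is no longer made by oxidative cyclisation and step 1 is not needed.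

**2. Step 2, absolute stereocontrol.** Enantio-induction at C8 by the iron phosphate is unprecedented for a stereocentre of this kind. Fallback, setting out from 2 and 4 and returning at 6: give up catalyst control and run the hetero-coupling with an achiral oxidant system (FeCl3/t-BuOOt-Bu in HFIP, or Ag2O in acetone). This gives the racemic trans compound, that is 6 together with its mirror image, the (2R,3R)-enantiomer of 6 F3. The two are separated by preparative chiral SFC on immobilised amylose tris(3,5-dimethylphenylcarbamate) (MeOH/CO2), and the (2S,3S) isomer is assigned by ECD.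

**3. Step 1, oxidative cyclisation of unprotected 1.** Oligomerisation or over-oxidation of the tetraphenol may outrun ring closure. Fallback, which sets out from no numbered compound (1 is replaced by two purchased building blocks) and returns at 4: domino Sonogashira coupling/cyclisation of 4-iodoresorcinol with 1-ethynyl-3,5-dimethoxybenzene (COc1cc(OC)cc(C#C)c1; PdCl2(PPh3)2, CuI, Et3N, DMF, 60 °C) gives 2-(3,5-dimethoxyphenyl)-1-benzofuran-6-ol F4. BBr3 (CH2Cl2, −78 °C → rt) demethylates it to 4.

## Further compounds

F1 | step 2 | (2S,3S)-3-(3,5-dihydroxyphenyl)-4-hydroxy-2-(4-hydroxyphenyl)-2,3-dihydro-1-benzofuran-6-carbaldehyde | Oc1ccc([C@H]2Oc3cc(C=O)cc(O)c3[C@@H]2c2cc(O)cc(O)c2)cc1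
F2 | step 2 | 5-[(2S,3S)-6-ethynyl-4-hydroxy-2-(4-hydroxyphenyl)-2,3-dihydro-1-benzofuran-3-yl]benzene-1,3-diol | Oc1ccc([C@H]2Oc3cc(C#C)cc(O)c3[C@@H]2c2cc(O)cc(O)c2)cc1
F3 | step 2 | 5-[(2R,3R)-4-hydroxy-6-(6-hydroxy-1-benzofuran-2-yl)-2-(4-hydroxyphenyl)-2,3-dihydro-1-benzofuran-3-yl]benzene-1,3-diol | Oc1ccc([C@@H]2Oc3cc(-c4cc5ccc(O)cc5o4)cc(O)c3[C@H]2c2cc(O)cc(O)c2)cc1
F4 | step 1 | 2-(3,5-dimethoxyphenyl)-1-benzofuran-6-ol | COc1cc(OC)cc(-c2cc3ccc(O)cc3o2)c1
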